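The vessel is closed and stirred at one temperature, so what leaves the substrate stays in the vessel as other species.

| flask | substrate | acid | remark | time |
|---|---|---|---|---|
| Wednesday's | 13 mM | 0.20 mM | run made earlier |  |
| Thursday's | 30 mM | 0.20 mM | run made earlier |  |
| flask | 20 mM | 0.200 mM |  | 20 h |

| run | time / h | substrate / % | target / % |
|---|---|---|---|
| Wednesday's | 1.33 | 35.8 | 12.0 |
| Wednesday's | 4.00 | 13.5 | 21.4 |
| Wednesday's | 6.00 | 8.6 | 24.8 |
| Wednesday's | 10.0 | 5.1 | 28.2 |
| Wednesday's | 15.0 | 3.8 | 32.0 |
| Wednesday's | 20.0 | 2.2 | 34.1 |
| Wednesday's | 25.0 | 2.0 | 34.8 |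
| Thursday's | 1.33 | 21.2 | 9.1 |
| Thursday's | 4.00 | 6.7 | 13.5 |
| Thursday's | 6.00 | 4.1 | 16.2 |
| Thursday's | 10.0 | 3.4 | 17.6 |
| Thursday's | 15.0 | 2.7 | 20.9 |
| Thursday's | 20.0 | 2.0 | 22.1 |
| Thursday's | 25.0 | 1.0 | 22.7 |

(standard deviation of a reading: 0.5 percentage points)

- part of the substrate that has reacted at 20 h
- pH of the solution at 20 h

- acid is the free proton; pH is minus the decimal logarithm of its molar concentration
- what has gone from substrate into another species counts as reacted, even if it can come back

At the first reading, Thursday's run keeps 21.2% of its substrate, less than the 35.8% of Wednesday's run, so the larger charge falls faster and the loss looks second order. Under such a loss the share left is h/(h+t), and h shrinks inversely with the charge. The first readings give h as 0.742 h on Wednesday and 0.358 h on Thursday.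

Scaled to this flask's charge and averaged, they give 0.509 h, the second-order half-life: the time in which such a loss halves the charge. But the rule needs testing at the late readings. At 20.0 h it gives 3.58% against Wednesday's 2.2%, and 1.76% against Thursday's 2.0%, so it may err by 1.4 percentage points.

For this flask it leaves 2.48%, so 97.5% has reacted. The pH is taken from the acid charge, as an assumption.

The forecast gives 97.7%, against 97.5% by this reckoning, and pH 3.7, noting that “nothing shows it being consumed”.

The flask gives 98.0% reacted and pH 3.70.

    substrate + acid → weak acid + acid + target (k = 10.5 L mol⁻¹ min⁻¹)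
    weak acid ⇌ conjugate base + acid, settled at all times (K = 2.00 × 10⁻⁸ M)
    substrate → weak acid + target (k = 5.16 × 10⁻⁴ min⁻¹)
    substrate ⇌ dormant form (K = 0.840, k = 0.00232 min⁻¹)
    2 substrate → self-condensation product (k = 0.560 L mol⁻¹ min⁻¹)

In the flask at 20.0 h, self-condensation product, each holding two substrate, accounts for 67.4% of the charge and target for 27.6%. The half-life 0.509 h gives 2.48% left at 20 h against 2.0% in the flask, and at 5.0 h in the same flask it gives 9.24% against 7.7%.

(The data were generated by integration with made-up constants, and the scatter is random.)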